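## Plan

- **Cuts:** the side chain is cut at C1'–C2' (olefination, then saturation) into a hexahydronaphthylmethyl phosphonium salt and a pre-formed 1,2-dioxane aldehyde. Ring A is opened at C5=C6 (ring-closing metathesis) and its C7–C8 arm is traced to a carboxyl group on C8a. Ring B is cut at C1–C8a, giving a 6-alkenyl-4-vinyl δ-lactone.
- **Enabling feature:** in ring B the gem-dimethyl quaternary C1 lies between the C8a stereocentre and the tetrasubstituted C2=C3 alkene. This is the pattern left when a C8a ester enolate adds by a [3,3] shift to a Me2C= terminus and the double bond moves to C2=C3.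
- **Forward order:** vinyl lactone → carbinol lactone → ring B (Ireland–Claisen ring contraction) → ring A (metathesis) → phosphonium salt. In parallel the dioxane is closed on an acyclic chain. Union, diimide reduction and oxidation to the acid finish the route.
- **Stereochemistry:** C4a comes from a Rh/(R)-BINAP vinyl addition. C8a is relayed from the lactone carbinol centre through the boat transition state. The quaternary dioxane carbon comes from (S)-2-methylglycidol (one inversion). The secondary dioxane carbon and the acid α-carbon come from an Evans syn aldol (inversion at the O-bearing carbon on ring closure).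

Key step: step 8

Locants: naphthalene numbering for the bicyclic core (C1 = CMe2, C2 = side-chain carbon, C4a/C8a = ring fusion); C1'/C2' are the two CH2 groups between C2 and the dioxane.

Assumption (chemistry): the methyllithium addition of step 6 is expected to show no useful 1,3-induction, so both carbinol epimers are carried into step 7 and the 4,6-trans lactone is isolated there by chromatography.

## Route

Step 1
Reactants: 1 3-methylbut-2-enal
Product: 3 2-bromo-3-methylbut-2-enal, via 2,3-dibromo-3-methylbutanal 2 (not isolated)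
Conditions: Br2, CH2Cl2, 0 °C; then Et3N, 0 °C → rt
Reagents that add atoms: bromine, BrBr
Why: Bromine adds across the enal C=C and triethylamine then removes the acidic α-proton with loss of the tertiary bromide (addition–elimination α-bromination of an enal), which should leave the vinylic bromide at C2.

Step 2
Reactants: 3 2-bromo-3-methylbut-2-enal
Product: 4 2-bromo-3-methylbut-2-en-1-ol
Conditions: NaBH4, CeCl3·7H2O, MeOH, 0 °C
Reagents that add atoms: none
Why: Luche reduction is a selective 1,2-reduction of an enal and should not touch the vinylic C–Br bond.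

Step 3
Reactants: 4 2-bromo-3-methylbut-2-en-1-ol
Product: 5 [(2-bromo-3-methylbut-2-en-1-yl)oxy](tert-butyl)diphenylsilane
Conditions: TBDPSCl, imidazole, CH2Cl2, rt
Reagents that add atoms: tert-butylchlorodiphenylsilane, CC(C)(C)[Si](Cl)(c1ccccc1)c1ccccc1
Why: Standard silylation of a primary alcohol; the bulky silyl group is chosen because it should also slow O→C silyl migration in the vinyllithium of step 5.

Step 4
Reactants: 6 5,6-dihydro-2H-pyran-2-one; 7 potassium vinyltrifluoroborate
Product: 8 (R)-4-vinyltetrahydro-2H-pyran-2-one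
Conditions: [Rh(cod)2]BF4 (3 mol %), (R)-BINAP, toluene/H2O, 100 °C
Reagents that add atoms: none
Why: Hayashi–Miyaura Rh/BINAP conjugate addition of an alkenylboron reagent to an α,β-unsaturated lactone; the (R)-BINAP–Rh–vinyl species should add to the enoate face that gives the 4R centre, following the facial preference established for cyclic enones and enoates.

Step 5
Reactants: 5 [(2-bromo-3-methylbut-2-en-1-yl)oxy](tert-butyl)diphenylsilane; 8 (R)-4-vinyltetrahydro-2H-pyran-2-one
Product: 10 (6R)-3-[(tert-butyldiphenylsilyloxy)methyl]-8-hydroxy-2-methyl-6-vinyloct-2-en-4-one, via [1-(tert-butyldiphenylsilyloxy)-3-methylbut-2-en-2-yl]lithium 9 (not isolated)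
Conditions: 5, t-BuLi (2 equiv), Et2O, −78 °C; then 8, −78 °C; aq. NH4Cl
Reagents that add atoms: none
Why: Bromine–lithium exchange gives the vinyllithium, which should add only once to the δ-lactone because the lithium lactolate does not collapse at −78 °C (organolithium mono-addition to a lactone); the existing stereocentre is not touched.

Step 6
Reactants: 10 (6R)-3-[(tert-butyldiphenylsilyloxy)methyl]-8-hydroxy-2-methyl-6-vinyloct-2-en-4-one; 11 methyllithium
Product: 12 (4RS,6R)-3-[(tert-butyldiphenylsilyloxy)methyl]-2,4-dimethyl-6-vinyloct-2-ene-4,8-diol (both C4 epimers)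
Conditions: MeLi (3 equiv), THF, −78 → −20 °C
Reagents that add atoms: none
Why: After deprotonation of the primary alcohol, methyllithium should add 1,2 to the hindered enone carbonyl (organolithium addition to a ketone); the remote C6 centre gives no reliable induction, so the new carbinol centre is expected as both epimers.

Step 7
Reactants: 12 (4RS,6R)-3-[(tert-butyldiphenylsilyloxy)methyl]-2,4-dimethyl-6-vinyloct-2-ene-4,8-diol
Product: 13 (4S,6R)-6-[1-(tert-butyldiphenylsilyloxy)-3-methylbut-2-en-2-yl]-6-methyl-4-vinyltetrahydro-2H-pyran-2-one (vinyl trans to the alkenyl group)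
Conditions: TEMPO (20 mol %), PhI(OAc)2 (2.5 equiv), CH2Cl2, rt; chromatography (removal of the C6 epimer)
Reagents that add atoms: none
Why: Oxidative lactonization of a 1,5-diol: the oxoammonium oxidant takes only the primary alcohol to the aldehyde, the tertiary alcohol traps it as a lactol and this is oxidized to the δ-lactone; no stereocentre is formed, and the rigid 4,6-trans lactone should separate from its cis epimer on silica.

Step 8
Reactants: 13 (4S,6R)-6-[1-(tert-butyldiphenylsilyloxy)-3-methylbut-2-en-2-yl]-6-methyl-4-vinyltetrahydro-2H-pyran-2-one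
Product: 16 (1S,6R)-3-[(tert-butyldiphenylsilyloxy)methyl]-2,2,4-trimethyl-6-vinylcyclohex-3-ene-1-carboxylic acid, via trimethylsilyl ketene acetal 14 (not isolated), via trimethylsilyl ester 15 (not isolated)
Conditions: LDA, TMSCl/Et3N, THF, −78 °C → rt; then PhMe, 100 °C; 1 M HCl work-up
Reagents that add atoms: none
Why: Kinetic deprotonation at C3 (the only α-CH2) with in situ O-silylation gives the cyclic silyl ketene acetal, whose C3=C2–O1–C6–C=CMe2 array should undergo a [3,3] sigmatropic shift that forms the C3–CMe2 bond and breaks the tertiary allylic O1–C6 bond. The closest known reaction type is the Ireland–Claisen ring contraction of 6-alkenyl δ-lactones (lactone enolate Claisen), used here with a fully substituted alkene terminus. Ring B closes in the pericyclic event itself; because C4–C5 tie C3 to C6, the six-atom transition state is forced into a boat (bicyclo[2.2.2]-like array) and no chair alternative exists. The new stereocentre (C1 of 16, the future C8a) is set by C6 of the lactone: the isopropylidene carbon can reach C3 only on the face that carries the alkenyl group, which is anti to the C4 vinyl group, so the carboxyl group ends cis to vinyl. The step needs regioselective enolization (one α-CH2), O- rather than C-silylation (internal TMSCl/Et3N quench) and an epimerically pure trans lactone; relief of strain at the crowded tertiary C–O bond and silyl ester formation should drive the sterically slow formation of the quaternary carbon and the tetrasubstituted alkene.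

Step 9
Reactants: 16 (1S,6R)-3-[(tert-butyldiphenylsilyloxy)methyl]-2,2,4-trimethyl-6-vinylcyclohex-3-ene-1-carboxylic acid
Product: 17 [(1S,6R)-3-[(tert-butyldiphenylsilyloxy)methyl]-2,2,4-trimethyl-6-vinylcyclohex-3-en-1-yl]methanol
Conditions: LiAlH4, THF, 0 °C → rt
Reagents that add atoms: none
Why: Hydride reduction of the carboxylic acid to the primary alcohol; C1 is not epimerized under these conditions and the silyl ether is stable.

Step 10
Reactants: 17 [(1S,6R)-3-[(tert-butyldiphenylsilyloxy)methyl]-2,2,4-trimethyl-6-vinylcyclohex-3-en-1-yl]methanol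
Product: 18 (1S,6R)-3-[(tert-butyldiphenylsilyloxy)methyl]-1-(iodomethyl)-2,2,4-trimethyl-6-vinylcyclohex-3-ene
Conditions: PPh3, I2, imidazole, CH2Cl2, rt
Reagents that add atoms: iodine, II
Why: Appel-type iodination of a primary alcohol; substitution occurs at the CH2 group only, so no stereocentre is involved.

Step 11
Reactants: 18 (1S,6R)-3-[(tert-butyldiphenylsilyloxy)methyl]-1-(iodomethyl)-2,2,4-trimethyl-6-vinylcyclohex-3-ene; 19 2-methylallylmagnesium chloride
Product: 20 (1S,6R)-3-[(tert-butyldiphenylsilyloxy)methyl]-2,2,4-trimethyl-1-(3-methylbut-3-en-1-yl)-6-vinylcyclohex-3-ene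
Conditions: Li2CuCl4 (5 mol %), THF, −20 °C → rt
Reagents that add atoms: none
Why: Copper-catalysed sp3–sp3 coupling (Kochi type) of a primary iodide with an allylic Grignard reagent, which should be reactive enough for this β-branched iodide; α- and γ-attack of the methallyl unit give the same product.

Step 12
Reactants: 20 (1S,6R)-3-[(tert-butyldiphenylsilyloxy)methyl]-2,2,4-trimethyl-1-(3-methylbut-3-en-1-yl)-6-vinylcyclohex-3-ene
Product: 21 tert-butyl{[(4aR,8aS)-1,1,3,6-tetramethyl-1,4,4a,7,8,8a-hexahydronaphthalen-2-yl]methoxy}diphenylsilane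
Conditions: Grubbs II catalyst (5 mol %), CH2Cl2 (dilute), 40 °C
Reagents that add atoms: none
Why: Ring-closing metathesis of the vinyl group with the 1,1-disubstituted alkene should close ring A as a trisubstituted cyclohexene; the two arms are cis on ring B, the tetrasubstituted alkene is inert, and no stereocentre is formed.

Step 13
Reactants: 21 tert-butyl{[(4aR,8aS)-1,1,3,6-tetramethyl-1,4,4a,7,8,8a-hexahydronaphthalen-2-yl]methoxy}diphenylsilane
Product: 22 [(4aR,8aS)-1,1,3,6-tetramethyl-1,4,4a,7,8,8a-hexahydronaphthalen-2-yl]methanol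
Conditions: TBAF, THF, rt
Reagents that add atoms: none
Why: Fluoride cleavage of the silyl ether frees the allylic alcohol.

Step 14
Reactants: 22 [(4aR,8aS)-1,1,3,6-tetramethyl-1,4,4a,7,8,8a-hexahydronaphthalen-2-yl]methanol
Product: 23 {[(4aR,8aS)-1,1,3,6-tetramethyl-1,4,4a,7,8,8a-hexahydronaphthalen-2-yl]methyl}triphenylphosphonium bromide
Conditions: PPh3·HBr, MeOH, rt
Reagents that add atoms: triphenylphosphine hydrobromide, Br.c1ccc(cc1)P(c1ccccc1)c1ccccc1
Why: Triphenylphosphonium bromide converts allylic alcohols of the β-cyclogeraniol type directly into the primary phosphonium salt (substitution through the allyl cation, phosphine attack at the less hindered terminus).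

Step 15
Reactants: 24 (S)-(2-methyloxiran-2-yl)methanol; 25 allylmagnesium chloride
Product: 26 (R)-2-methylhex-5-ene-1,2-diol
Conditions: CuI (10 mol %), THF, −30 → 0 °C (2.5 equiv of 25)
Reagents that add atoms: none
Why: Copper-catalysed epoxide opening by the allyl Grignard reagent at the CH2 terminus; the quaternary stereocentre is not involved (its descriptor changes from S to R by priority only).

Step 16
Reactants: 26 (R)-2-methylhex-5-ene-1,2-diol
Product: 28 (R)-2-(but-3-en-1-yl)-2-methyloxirane, via primary tosylate 27 (not isolated)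
Conditions: TsCl, Et3N, Bu2SnO (cat.), CH2Cl2, rt; then K2CO3, MeOH, rt
Reagents that add atoms: none
Why: Tin-mediated selective tosylation of the primary alcohol followed by Williamson closure by the tertiary alkoxide re-forms the 2,2-disubstituted epoxide without touching the stereocentre.

Step 17
Reactants: 28 (R)-2-(but-3-en-1-yl)-2-methyloxirane
Product: 30 3-[(2R)-2-methyloxiran-2-yl]propanal, via secondary ozonide 29 (not isolated)
Conditions: O3, CH2Cl2, −78 °C; then PPh3, −78 °C → rt
Reagents that add atoms: ozone, [O-][O+]=O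
Why: Ozonolysis with reductive work-up cleaves the terminal alkene to the aldehyde; epoxides are inert to ozone.

Step 18
Reactants: 31 (R)-4-benzyl-3-propionyloxazolidin-2-one; 30 3-[(2R)-2-methyloxiran-2-yl]propanal
Product: 33 (4R)-4-benzyl-3-{(2R,3S)-3-hydroxy-2-methyl-5-[(2R)-2-methyloxiran-2-yl]pentanoyl}oxazolidin-2-one, via dibutylboron (Z)-enolate 32 (not isolated)
Conditions: Bu2BOTf, iPr2NEt, CH2Cl2, −78 → 0 °C; then 30, −78 → 0 °C; pH 7 buffer, MeOH, H2O2, 0 °C
Reagents that add atoms: none
Why: Evans syn aldol: the (Z)-boron enolate reacts through a Zimmerman–Traxler chair in which the (R)-benzyl auxiliary fixes the enolate face, which should give the 2R,3S syn adduct; the work-up is kept neutral to preserve the acid-sensitive epoxide.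

Step 19
Reactants: 33 (4R)-4-benzyl-3-{(2R,3S)-3-hydroxy-2-methyl-5-[(2R)-2-methyloxiran-2-yl]pentanoyl}oxazolidin-2-one
Product: 34 (2S,3S)-2-methyl-5-[(2R)-2-methyloxiran-2-yl]pentane-1,3-diol
Conditions: LiBH4, MeOH (1 equiv), THF, 0 °C
Reagents that add atoms: none
Why: Reductive cleavage of the N-acyl oxazolidinone by lithium borohydride gives the primary alcohol and releases the auxiliary; the hindered 2,2-disubstituted epoxide should be much slower to react at 0 °C.

Step 20
Reactants: 34 (2S,3S)-2-methyl-5-[(2R)-2-methyloxiran-2-yl]pentane-1,3-diol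
Product: 35 (2S,3S)-1-[(tert-butyldiphenylsilyl)oxy]-2-methyl-5-[(2R)-2-methyloxiran-2-yl]pentan-3-ol
Conditions: TBDPSCl, imidazole, CH2Cl2, 0 °C
Reagents that add atoms: tert-butylchlorodiphenylsilane, CC(C)(C)[Si](Cl)(c1ccccc1)c1ccccc1
Why: The bulky silyl chloride should react with the primary alcohol in preference to the secondary one; the acid-stable TBDPS group is chosen to survive step 22.

Step 21
Reactants: 35 (2S,3S)-1-[(tert-butyldiphenylsilyl)oxy]-2-methyl-5-[(2R)-2-methyloxiran-2-yl]pentan-3-ol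
Product: 36 (2S,3S)-1-[(tert-butyldiphenylsilyl)oxy]-2-methyl-5-[(2R)-2-methyloxiran-2-yl]pentan-3-yl methanesulfonate
Conditions: MsCl, Et3N, CH2Cl2, 0 °C
Reagents that add atoms: methanesulfonyl chloride, CS(=O)(=O)Cl
Why: Mesylation of the secondary alcohol proceeds with retention (O–S bond formation) and removes the free hydroxyl that could otherwise open the epoxide to a tetrahydrofuran.

Step 22
Reactants: 36 (2S,3S)-1-[(tert-butyldiphenylsilyl)oxy]-2-methyl-5-[(2R)-2-methyloxiran-2-yl]pentan-3-yl methanesulfonate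
Product: 37 (2S,3S,6S)-1-[(tert-butyldiphenylsilyl)oxy]-6-hydroperoxy-7-hydroxy-2,6-dimethylheptan-3-yl methanesulfonate
Conditions: H2O2 (anhydrous, in Et2O), phosphomolybdic acid (cat.), Et2O, rt
Reagents that add atoms: hydrogen peroxide, OO
Why: Molybdenum-catalysed perhydrolysis of a 2,2-disubstituted epoxide: H2O2 should attack the tertiary carbon of the activated epoxide from the back side (borderline SN2), so the hydroperoxy-bearing quaternary centre is set by inversion of the (R)-epoxide carbon.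

Step 23
Reactants: 37 (2S,3S,6S)-1-[(tert-butyldiphenylsilyl)oxy]-6-hydroperoxy-7-hydroxy-2,6-dimethylheptan-3-yl methanesulfonate
Product: 38 [(3S,6R)-6-{(2S)-1-[(tert-butyldiphenylsilyl)oxy]propan-2-yl}-3-methyl-1,2-dioxan-3-yl]methanol
Conditions: KOtBu (1 equiv), 18-crown-6, THF, 0 °C
Reagents that add atoms: none
Why: Intramolecular alkylation of the hydroperoxide anion by the secondary mesylate (6-exo-tet SN2) should close the 1,2-dioxane with inversion at the secondary carbon; the hydroperoxide is far more acidic than the primary alcohol and is deprotonated first.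

Step 24
Reactants: 38 [(3S,6R)-6-{(2S)-1-[(tert-butyldiphenylsilyl)oxy]propan-2-yl}-3-methyl-1,2-dioxan-3-yl]methanol
Product: 39 (3S,6R)-6-{(2S)-1-[(tert-butyldiphenylsilyl)oxy]propan-2-yl}-3-methyl-1,2-dioxane-3-carbaldehyde
Conditions: Dess–Martin periodinane, NaHCO3, CH2Cl2, 0 °C → rt
Reagents that add atoms: none
Why: Dess–Martin oxidation of the primary alcohol; the aldehyde has no α-hydrogen and dialkyl peroxides tolerate the reagent.

Step 25
Reactants: 23 {[(4aR,8aS)-1,1,3,6-tetramethyl-1,4,4a,7,8,8a-hexahydronaphthalen-2-yl]methyl}triphenylphosphonium bromide; 39 (3S,6R)-6-{(2S)-1-[(tert-butyldiphenylsilyl)oxy]propan-2-yl}-3-methyl-1,2-dioxane-3-carbaldehyde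
Product: 41 tert-butyl{(2S)-2-[(3R,6S)-6-methyl-6-{2-[(4aR,8aS)-1,1,3,6-tetramethyl-1,4,4a,7,8,8a-hexahydronaphthalen-2-yl]ethenyl}-1,2-dioxan-3-yl]propoxy}diphenylsilane (E/Z mixture), via phosphonium ylide 40 (not isolated)
Conditions: 23, NaHMDS, THF, −78 → 0 °C; then 39, −78 °C → rt
Reagents that add atoms: none
Why: Wittig olefination of a semi-stabilized allylic ylide of the β-cyclogeranyl type with a non-enolizable aldehyde; the alkene geometry does not matter because this bond is reduced in the next step, and no stereocentre is touched.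

Step 26
Reactants: 41 tert-butyl{(2S)-2-[(3R,6S)-6-methyl-6-{2-[(4aR,8aS)-1,1,3,6-tetramethyl-1,4,4a,7,8,8a-hexahydronaphthalen-2-yl]ethenyl}-1,2-dioxan-3-yl]propoxy}diphenylsilane
Product: 42 tert-butyl{(2S)-2-[(3R,6R)-6-methyl-6-{2-[(4aR,8aS)-1,1,3,6-tetramethyl-1,4,4a,7,8,8a-hexahydronaphthalen-2-yl]ethyl}-1,2-dioxan-3-yl]propoxy}diphenylsilane
Conditions: KO2C–N=N–CO2K, AcOH, MeOH/CH2Cl2, 0 °C → rt (added in portions, reaction followed closely)
Reagents that add atoms: none
Why: Diimide reduction: concerted syn transfer of H2 should reduce the 1,2-disubstituted alkene faster than the tri- and tetrasubstituted ring alkenes and, unlike catalytic hydrogenation, leaves the O–O bond intact.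

Step 27
Reactants: 42 tert-butyl{(2S)-2-[(3R,6R)-6-methyl-6-{2-[(4aR,8aS)-1,1,3,6-tetramethyl-1,4,4a,7,8,8a-hexahydronaphthalen-2-yl]ethyl}-1,2-dioxan-3-yl]propoxy}diphenylsilane
Product: 43 (2S)-2-[(3R,6R)-6-methyl-6-{2-[(4aR,8aS)-1,1,3,6-tetramethyl-1,4,4a,7,8,8a-hexahydronaphthalen-2-yl]ethyl}-1,2-dioxan-3-yl]propan-1-ol
Conditions: TBAF, AcOH, THF, rt
Reagents that add atoms: none
Why: Buffered fluoride desilylation; the acetic acid keeps the medium from becoming basic enough to trigger β-elimination of the peroxide.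

Step 28
Reactants: 43 (2S)-2-[(3R,6R)-6-methyl-6-{2-[(4aR,8aS)-1,1,3,6-tetramethyl-1,4,4a,7,8,8a-hexahydronaphthalen-2-yl]ethyl}-1,2-dioxan-3-yl]propan-1-ol
Product: 44 (2R)-2-[(3R,6R)-6-methyl-6-{2-[(4aR,8aS)-1,1,3,6-tetramethyl-1,4,4a,7,8,8a-hexahydronaphthalen-2-yl]ethyl}-1,2-dioxan-3-yl]propanoic acid (CNP0122760.1)
Conditions: TEMPO (cat.), PhI(OAc)2 (2.2 equiv), MeCN/pH 7 buffer, rt
Reagents that add atoms: water, O
Why: TEMPO/PhI(OAc)2 oxidation in aqueous acetonitrile takes the primary alcohol through the aldehyde hydrate to the acid under near-neutral conditions, which should leave the peroxide, the ring alkenes and the α-stereocentre untouched.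

## Compound list

1 | 3-methylbut-2-enal | CC(C)=CC=O | starting material
2 | 2,3-dibromo-3-methylbutanal (racemic) | CC(C)(Br)C(Br)C=O | intermediate
3 | 2-bromo-3-methylbut-2-enal | CC(C)=C(Br)C=O | intermediate
4 | 2-bromo-3-methylbut-2-en-1-ol | CC(C)=C(Br)CO | intermediate
5 | [(2-bromo-3-methylbut-2-en-1-yl)oxy](tert-butyl)diphenylsilane | CC(C)=C(Br)CO[Si](c1ccccc1)(c1ccccc1)C(C)(C)C | intermediate
6 | 5,6-dihydro-2H-pyran-2-one | O=C1C=CCCO1 | starting material
7 | potassium vinyltrifluoroborate | C=C[B-](F)(F)F.[K+] | starting material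
8 | (R)-4-vinyltetrahydro-2H-pyran-2-one | O=C1C[C@H](C=C)CCO1 | intermediate
9 | [1-(tert-butyldiphenylsilyloxy)-3-methylbut-2-en-2-yl]lithium | [Li]C(CO[Si](c1ccccc1)(c1ccccc1)C(C)(C)C)=C(C)C | intermediate
10 | (6R)-3-[(tert-butyldiphenylsilyloxy)methyl]-8-hydroxy-2-methyl-6-vinyloct-2-en-4-one | CC(C)=C(CO[Si](c1ccccc1)(c1ccccc1)C(C)(C)C)C(=O)C[C@H](C=C)CCO | intermediate
11 | methyllithium | [Li]C | starting material
12 | (4RS,6R)-3-[(tert-butyldiphenylsilyloxy)methyl]-2,4-dimethyl-6-vinyloct-2-ene-4,8-diol (both C4 epimers) | CC(C)=C(CO[Si](c1ccccc1)(c1ccccc1)C(C)(C)C)C(C)(O)C[C@H](C=C)CCO | intermediate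
13 | (4S,6R)-6-[1-(tert-butyldiphenylsilyloxy)-3-methylbut-2-en-2-yl]-6-methyl-4-vinyltetrahydro-2H-pyran-2-one (vinyl trans to alkenyl) | O=C1C[C@@H](C=C)C[C@](C)(C(CO[Si](c2ccccc2)(c2ccccc2)C(C)(C)C)=C(C)C)O1 | intermediate
14 | trimethylsilyl ketene acetal of 13 (6-trimethylsilyloxy-3,4-dihydro-2H-pyran, stereocentres as in 13) | C[Si](C)(C)OC1=C[C@@H](C=C)C[C@](C)(C(CO[Si](c2ccccc2)(c2ccccc2)C(C)(C)C)=C(C)C)O1 | intermediate
15 | trimethylsilyl (1S,6R)-3-[(tert-butyldiphenylsilyloxy)methyl]-2,2,4-trimethyl-6-vinylcyclohex-3-ene-1-carboxylate | C=C[C@H]1CC(C)=C(CO[Si](c2ccccc2)(c2ccccc2)C(C)(C)C)C(C)(C)[C@H]1C(=O)O[Si](C)(C)C | intermediate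
16 | (1S,6R)-3-[(tert-butyldiphenylsilyloxy)methyl]-2,2,4-trimethyl-6-vinylcyclohex-3-ene-1-carboxylic acid (vinyl and carboxyl cis) | C=C[C@H]1CC(C)=C(CO[Si](c2ccccc2)(c2ccccc2)C(C)(C)C)C(C)(C)[C@H]1C(=O)O | intermediate
17 | [(1S,6R)-3-[(tert-butyldiphenylsilyloxy)methyl]-2,2,4-trimethyl-6-vinylcyclohex-3-en-1-yl]methanol | C=C[C@H]1CC(C)=C(CO[Si](c2ccccc2)(c2ccccc2)C(C)(C)C)C(C)(C)[C@H]1CO | intermediate
18 | (1S,6R)-3-[(tert-butyldiphenylsilyloxy)methyl]-1-(iodomethyl)-2,2,4-trimethyl-6-vinylcyclohex-3-ene | C=C[C@H]1CC(C)=C(CO[Si](c2ccccc2)(c2ccccc2)C(C)(C)C)C(C)(C)[C@H]1CI | intermediate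
19 | 2-methylallylmagnesium chloride | C=C(C)C[Mg]Cl | starting material
20 | (1S,6R)-3-[(tert-butyldiphenylsilyloxy)methyl]-2,2,4-trimethyl-1-(3-methylbut-3-en-1-yl)-6-vinylcyclohex-3-ene | C=C[C@H]1CC(C)=C(CO[Si](c2ccccc2)(c2ccccc2)C(C)(C)C)C(C)(C)[C@H]1CCC(C)=C | intermediate
21 | tert-butyl{[(4aR,8aS)-1,1,3,6-tetramethyl-1,4,4a,7,8,8a-hexahydronaphthalen-2-yl]methoxy}diphenylsilane (cis ring fusion) | CC1=C[C@H]2CC(C)=C(CO[Si](c3ccccc3)(c3ccccc3)C(C)(C)C)C(C)(C)[C@H]2CC1 | intermediate
22 | [(4aR,8aS)-1,1,3,6-tetramethyl-1,4,4a,7,8,8a-hexahydronaphthalen-2-yl]methanol | CC1=C[C@H]2CC(C)=C(CO)C(C)(C)[C@H]2CC1 | intermediate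
23 | {[(4aR,8aS)-1,1,3,6-tetramethyl-1,4,4a,7,8,8a-hexahydronaphthalen-2-yl]methyl}triphenylphosphonium bromide | CC1=C[C@H]2CC(C)=C(C[P+](c3ccccc3)(c3ccccc3)c3ccccc3)C(C)(C)[C@H]2CC1.[Br-] | intermediate
24 | (S)-(2-methyloxiran-2-yl)methanol [(S)-2-methylglycidol] | OC[C@@]1(C)CO1 | starting material
25 | allylmagnesium chloride | C=CC[Mg]Cl | starting material
26 | (R)-2-methylhex-5-ene-1,2-diol | C=CCC[C@@](C)(O)CO | intermediate
27 | (R)-2-hydroxy-2-methylhex-5-en-1-yl 4-methylbenzenesulfonate | C=CCC[C@@](C)(O)COS(=O)(=O)c1ccc(C)cc1 | intermediate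
28 | (R)-2-(but-3-en-1-yl)-2-methyloxirane | C=CCC[C@]1(C)CO1 | intermediate
29 | 3-{2-[(2R)-2-methyloxiran-2-yl]ethyl}-1,2,4-trioxolane (secondary ozonide, trioxolane carbon unassigned) | C1OC(CC[C@]2(C)CO2)OO1 | intermediate
30 | 3-[(2R)-2-methyloxiran-2-yl]propanal | O=CCC[C@]1(C)CO1 | intermediate
31 | (R)-4-benzyl-3-propionyloxazolidin-2-one | CCC(=O)N1[C@H](Cc2ccccc2)COC1=O | starting material
32 | (R)-4-benzyl-3-[(Z)-1-(dibutylboryloxy)prop-1-en-1-yl]oxazolidin-2-one | C/C=C(\OB(CCCC)CCCC)N1[C@H](Cc2ccccc2)COC1=O | intermediate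
33 | (4R)-4-benzyl-3-{(2R,3S)-3-hydroxy-2-methyl-5-[(2R)-2-methyloxiran-2-yl]pentanoyl}oxazolidin-2-one | C1O[C@]1(C)CC[C@@H]([C@@H](C)C(=O)N2[C@H](Cc3ccccc3)COC2=O)O | intermediate
34 | (2S,3S)-2-methyl-5-[(2R)-2-methyloxiran-2-yl]pentane-1,3-diol | C1O[C@]1(C)CC[C@@H]([C@@H](C)CO)O | intermediate
35 | (2S,3S)-1-[(tert-butyldiphenylsilyl)oxy]-2-methyl-5-[(2R)-2-methyloxiran-2-yl]pentan-3-ol | C1O[C@]1(C)CC[C@@H]([C@@H](C)CO[Si](c2ccccc2)(c2ccccc2)C(C)(C)C)O | intermediate
36 | (2S,3S)-1-[(tert-butyldiphenylsilyl)oxy]-2-methyl-5-[(2R)-2-methyloxiran-2-yl]pentan-3-yl methanesulfonate | C1O[C@]1(C)CC[C@@H]([C@@H](C)CO[Si](c2ccccc2)(c2ccccc2)C(C)(C)C)OS(C)(=O)=O | intermediate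
37 | (2S,3S,6S)-1-[(tert-butyldiphenylsilyl)oxy]-6-hydroperoxy-7-hydroxy-2,6-dimethylheptan-3-yl methanesulfonate | OC[C@@](C)(OO)CC[C@@H]([C@@H](C)CO[Si](c1ccccc1)(c1ccccc1)C(C)(C)C)OS(C)(=O)=O | intermediate
38 | [(3S,6R)-6-{(2S)-1-[(tert-butyldiphenylsilyl)oxy]propan-2-yl}-3-methyl-1,2-dioxan-3-yl]methanol | OC[C@]1(C)CC[C@H]([C@@H](C)CO[Si](c2ccccc2)(c2ccccc2)C(C)(C)C)OO1 | intermediate
39 | (3S,6R)-6-{(2S)-1-[(tert-butyldiphenylsilyl)oxy]propan-2-yl}-3-methyl-1,2-dioxane-3-carbaldehyde | O=C[C@]1(C)CC[C@H]([C@@H](C)CO[Si](c2ccccc2)(c2ccccc2)C(C)(C)C)OO1 | intermediate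
40 | {[(4aR,8aS)-1,1,3,6-tetramethyl-1,4,4a,7,8,8a-hexahydronaphthalen-2-yl]methylidene}triphenylphosphorane | CC1=C[C@H]2CC(C)=C(C=P(c3ccccc3)(c3ccccc3)c3ccccc3)C(C)(C)[C@H]2CC1 | intermediate
41 | tert-butyl{(2S)-2-[(3R,6S)-6-methyl-6-{2-[(4aR,8aS)-1,1,3,6-tetramethyl-1,4,4a,7,8,8a-hexahydronaphthalen-2-yl]ethenyl}-1,2-dioxan-3-yl]propoxy}diphenylsilane (E/Z mixture) | CC1=C[C@H]2CC(C)=C(C=C[C@]3(C)CC[C@H]([C@@H](C)CO[Si](c4ccccc4)(c4ccccc4)C(C)(C)C)OO3)C(C)(C)[C@H]2CC1 | intermediate
42 | tert-butyl{(2S)-2-[(3R,6R)-6-methyl-6-{2-[(4aR,8aS)-1,1,3,6-tetramethyl-1,4,4a,7,8,8a-hexahydronaphthalen-2-yl]ethyl}-1,2-dioxan-3-yl]propoxy}diphenylsilane | CC1=C[C@H]2CC(C)=C(CC[C@]3(C)CC[C@H]([C@@H](C)CO[Si](c4ccccc4)(c4ccccc4)C(C)(C)C)OO3)C(C)(C)[C@H]2CC1 | intermediate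
43 | (2S)-2-[(3R,6R)-6-methyl-6-{2-[(4aR,8aS)-1,1,3,6-tetramethyl-1,4,4a,7,8,8a-hexahydronaphthalen-2-yl]ethyl}-1,2-dioxan-3-yl]propan-1-ol | CC1=C[C@H]2CC(C)=C(CC[C@]3(C)CC[C@H]([C@@H](C)CO)OO3)C(C)(C)[C@H]2CC1 | intermediate
44 | (2R)-2-[(3R,6R)-6-methyl-6-{2-[(4aR,8aS)-1,1,3,6-tetramethyl-1,4,4a,7,8,8a-hexahydronaphthalen-2-yl]ethyl}-1,2-dioxan-3-yl]propanoic acid | CC1=C[C@H]2CC(C)=C(CC[C@]3(C)CC[C@H]([C@@H](C)C(=O)O)OO3)C(C)(C)[C@H]2CC1 | target

## Step count and risks

Total: 28 steps. Longest linear sequence: 17 steps (steps 1–3, 5–14, 25–28). The lactone branch (step 4) and the dioxane branch (steps 15–24) are shorter.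

Steps most likely to fail:

1. Step 8 (ring contraction). The boat transition state must bring a secondary enolate carbon onto a fully substituted alkene carbon. If the shift is too slow, ionisation of the tertiary allylic C–O bond of the ketene acetal (loss of the silyl carboxylate, diene formation) or simple desilylation back to the lactone can take over. The fallback sets out from 13 and moves the same bond formation to the ether oxidation level, where there is no carboxylate leaving group and no labile silyl group. DIBAL reduction should give the 2-hydroxytetrahydropyran (lactol) F1. Dehydration with MsCl/Et3N should give the 2-alkenyl-3,4-dihydro-2H-pyran F2. Its allyl vinyl ether can be heated to 180–200 °C in a sealed tube for the same boat [3,3] shift, giving the cis cyclohexenecarbaldehyde F3. Immediate NaBH4 reduction rejoins the route at alcohol 17.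

2. Step 22 (with its partner, step 23). In step 22 the activated epoxide may ionise to a tertiary cation before H2O2 attacks, which would erode the configuration of the quaternary peroxy carbon. In step 23 the β-hydroxy hydroperoxide may fragment under base instead of cyclizing. The fallback sets out from mesylate 36 and reverses the order of the two C–O bond formations. SN2 displacement of the mesylate with 2-methoxyprop-2-yl hydroperoxide and CsOH in DMF should give the peroxyketal F4, with inversion at the secondary carbon. Aqueous acetic acid should free the secondary hydroperoxide F5. A catalytic amount of camphorsulfonic acid should then make it open the epoxide intramolecularly at the tertiary carbon (6-exo, back-side attack enforced by the tether). This gives dioxane alcohol 38 through the same two inversions.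

3. Step 25 (Wittig union). Both partners are hindered: the ylide carbon is flanked by the gem-dimethyl carbon and the ring methyl group, and the aldehyde is α-quaternary. Slow oxaphosphetane formation would leave the ylide time to decompose or to attack the O–O bond. The fallback sets out from alcohol 22 and uses a smaller carbanion in a Julia–Kocienski olefination. Mitsunobu reaction with 1-phenyl-1H-tetrazole-5-thiol should give the tetrazolyl sulfide F6. Molybdate/H2O2 oxidation should give the tetrazolyl sulfone F7. KHMDS-mediated coupling with aldehyde 39 under Barbier conditions then rejoins the route at diene 41.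

Further compounds

F1 | step 8 | (4S,6R)-6-[1-(tert-butyldiphenylsilyloxy)-3-methylbut-2-en-2-yl]-6-methyl-4-vinyltetrahydro-2H-pyran-2-ol (anomers) | OC1C[C@@H](C=C)C[C@](C)(C(CO[Si](c2ccccc2)(c2ccccc2)C(C)(C)C)=C(C)C)O1
F2 | step 8 | (2R,4R)-2-[1-(tert-butyldiphenylsilyloxy)-3-methylbut-2-en-2-yl]-2-methyl-4-vinyl-3,4-dihydro-2H-pyran | C1=C[C@@H](C=C)C[C@](C)(C(CO[Si](c2ccccc2)(c2ccccc2)C(C)(C)C)=C(C)C)O1
F3 | step 8 | (1S,6R)-3-[(tert-butyldiphenylsilyloxy)methyl]-2,2,4-trimethyl-6-vinylcyclohex-3-ene-1-carbaldehyde | C=C[C@H]1CC(C)=C(CO[Si](c2ccccc2)(c2ccccc2)C(C)(C)C)C(C)(C)[C@H]1C=O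
F4 | step 22 | tert-butyl{(2S,3R)-3-[(2-methoxypropan-2-yl)peroxy]-2-methyl-5-[(2R)-2-methyloxiran-2-yl]pentyloxy}diphenylsilane | C1O[C@]1(C)CC[C@H]([C@@H](C)CO[Si](c2ccccc2)(c2ccccc2)C(C)(C)C)OOC(C)(C)OC
F5 | step 22 | (2S,3R)-1-[(tert-butyldiphenylsilyl)oxy]-2-methyl-5-[(2R)-2-methyloxiran-2-yl]pentan-3-yl hydroperoxide | C1O[C@]1(C)CC[C@H]([C@@H](C)CO[Si](c2ccccc2)(c2ccccc2)C(C)(C)C)OO
F6 | step 25 | 1-phenyl-5-({[(4aR,8aS)-1,1,3,6-tetramethyl-1,4,4a,7,8,8a-hexahydronaphthalen-2-yl]methyl}sulfanyl)-1H-tetrazole | CC1=C[C@H]2CC(C)=C(CSc3nnnn3-c3ccccc3)C(C)(C)[C@H]2CC1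
F7 | step 25 | 1-phenyl-5-({[(4aR,8aS)-1,1,3,6-tetramethyl-1,4,4a,7,8,8a-hexahydronaphthalen-2-yl]methyl}sulfonyl)-1H-tetrazole | CC1=C[C@H]2CC(C)=C(CS(=O)(=O)c3nnnn3-c3ccccc3)C(C)(C)[C@H]2CC1
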